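Altisin is disconnected at the C4a–C5 bond, so that ring A is unravelled to a four-membered ring. The ring A pattern (free OH on C5, H on C6, OMe on C7 and C8) maps atom for atom onto C1=O, C2–H, C3–OMe and C4–OMe of a cyclobutenone attached through C4 to C2 of a 6-aryl-4-pyranone, in which rings B and C are already complete. Heating this isomer of the target opens the strained ring to a dienylketene that closes onto pyranone C3 and enolises; ring A, the C4a–C5 bond and the unprotected C5 phenol thus arise in one neutral operation. The precursor is assembled from a magnesiated pyranone and methyl semisquarate.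

Key step: step 5

Assumption: every intermediate that holds a stereocenter is carried as a racemate. All these centers are erased on the way and altisin is achiral, so no stereocontrol is planned.

Step 1
Reactants: 1 (E)-4-methoxybut-3-en-2-one; 2 2,6-dimethoxybenzoyl chloride
Product: 5 2-(2,6-dimethoxyphenyl)-4H-pyran-4-one, via lithium dienolate 3 (not isolated), via methoxyenone diketone 4 (not isolated)
Conditions: 1 (2 equiv), LiN(SiMe3)2 (2 equiv), THF, −78 °C; 2 (1 equiv), −78 °C; cold 1 M HCl; crude 4, CF3CO2H (cat.), toluene, rt
Reagents that add atoms: none
Why: Kinetic deprotonation of the methyl group gives cross-conjugated dienolate 3, Claisen-type C-acylation by the aroyl chloride gives 1,3-diketone 4 (the second equivalent of 3 takes up its acidic proton), and acid then triggers 6-endo oxa-Michael addition of the aryl-side enol to the β-methoxyenone with loss of methanol, the established γ-pyranone synthesis from acid chlorides, which delivers rings B and C at the final oxidation level so that no dehydrogenation is needed.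

Step 2
Reactants: 6 dimethyl squarate (3,4-dimethoxycyclobut-3-ene-1,2-dione)
Product: 8 methyl semisquarate (3-methoxycyclobut-3-ene-1,2-dione), via hydroxycyclobutenone 7 (not isolated)
Conditions: LiAlH(OtBu)3 (1.05 equiv), THF, −20 °C; aq. HCl quench; crude 7, conc. HCl (cat.), CH2Cl2, rt
Reagents that add atoms: none
Why: The bulky hydride should stop after 1,2-reduction of one carbonyl group because the aluminium alkoxide of 7 keeps only a vinylogous ester carbonyl, and acid then ionises the allylic carbinol to a methoxy-stabilised cyclobutenyl cation that takes water back at the distal methoxy-bearing carbon and expels methanol (carbonyl reduction followed by acid-catalysed 1,3-transposition, the standard passage from a squarate diester to a semisquarate); the stereocenter of racemic 7 disappears in the process.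

Step 3
Reactants: 5 2-(2,6-dimethoxyphenyl)-4H-pyran-4-one; 8 methyl semisquarate
Product: 10 4-[6-(2,6-dimethoxyphenyl)-4-oxo-4H-pyran-2-yl]-4-hydroxy-3-methoxycyclobut-2-en-1-one (racemic), via pyranonylmagnesium chloride 9 (not isolated)
Conditions: 5, TMPMgCl·LiCl (1.1 equiv; TMP = 2,2,6,6-tetramethylpiperidide), THF, −40 °C; 8 (1.2 equiv), −78 °C; aq. NH4Cl
Reagents that add atoms: none
Why: TMPMgCl·LiCl should remove C6–H, the most acidic ring proton because it lies next to the ring oxygen and β to the magnesium-complexed carbonyl group (directed magnesiation of a β-alkoxyenone; anisole-type C–H bonds are inert at this temperature), and alkenyl Grignard reagent 9 then adds 1,2 to the ketone-like C2 carbonyl of 8 and not to C1, which is deactivated as a vinylogous ester, so that the carbinol carbon ends up next to the methoxy-bearing carbon; the new quaternary stereocenter forms without control as a racemate.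

Step 4
Reactants: 10 4-[6-(2,6-dimethoxyphenyl)-4-oxo-4H-pyran-2-yl]-4-hydroxy-3-methoxycyclobut-2-en-1-one
Product: 11 4-[6-(2,6-dimethoxyphenyl)-4-oxo-4H-pyran-2-yl]-3,4-dimethoxycyclobut-2-en-1-one (racemic)
Conditions: MeI (10 equiv), Ag2O (2 equiv), 4 Å molecular sieves, MeCN, rt, dark
Reagents that add atoms: iodomethane, CI
Why: Purdie methylation (Ag2O-assisted Williamson-type etherification) runs without a soluble strong base, which base-labile tertiary 4-hydroxycyclobutenones tolerate, and MeI is too weak an alkylating agent to convert the pyranone carbonyl oxygen into a methoxypyrylium salt, as MeOTf or Me3OBF4 would; the stereocenter is untouched.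

Step 5
Reactants: 11 4-[6-(2,6-dimethoxyphenyl)-4-oxo-4H-pyran-2-yl]-3,4-dimethoxycyclobut-2-en-1-one
Product: 14 altisin (5-hydroxy-7,8-dimethoxy-2-(2,6-dimethoxyphenyl)-4H-chromen-4-one), via dienylketene 12 (not isolated), via cyclohexadienone 13 (not isolated)
Conditions: degassed dry p-xylene (0.01 M), 138 °C, Ar
Reagents that add atoms: none
Why: Heat cleaves the C1–C4 bond of 11 in a conrotatory 4π electrocyclic ring opening to dienylketene 12. The electrophilic ketene carbon then bonds to pyranone C3, the nucleophilic β-carbon of the ring enol ether, in a disrotatory 6π electrocyclisation that forms C4a–C5 and closes ring A as a six-membered carbocycle, and dienone 13, whose C4a–H sits between two carbonyl groups, enolises at once to the hydrogen-bonded C5 phenol. The closest known reaction type is the thermal ring expansion of 4-aryl-, 4-heteroaryl- and 4-alkenyl-4-alkoxycyclobutenones to hydroquinone monoethers (Moore-type rearrangement), of which this is an application to a 4-oxopyran-2-yl group. No stereocenter has to be controlled, since that of 11 is lost on ring opening and that of 13 on enolisation. The selectivity required is torquoselectivity, secured by the donor methoxy group on C4, which prefers outward rotation and thereby swings the pyranonyl group to the ketene side, while ketene of the other geometry can only revert to 11. Regiochemistry is fixed by the substrate, because the attachment carbon has only C3 and the ring oxygen as neighbours, and the neutral hydrocarbon medium gives ring C no chance to open and reclose to the 5,6,7-oxygenated isomer (Wessely–Moser rearrangement).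

Compound list
1 | (E)-4-methoxybut-3-en-2-one | CO/C=C/C(C)=O | starting material
2 | 2,6-dimethoxybenzoyl chloride | COc1cccc(OC)c1C(=O)Cl | starting material
3 | lithium dienolate: lithium (E)-4-methoxybuta-1,3-dien-2-olate | [Li+].[O-]C(=C)/C=C/OC | intermediate
4 | methoxyenone diketone: (E)-1-(2,6-dimethoxyphenyl)-5-methoxypent-4-ene-1,3-dione | COc1cccc(OC)c1C(=O)CC(=O)/C=C/OC | intermediate
5 | 2-(2,6-dimethoxyphenyl)-4H-pyran-4-one | COc1cccc(OC)c1-c1cc(=O)cco1 | intermediate
6 | dimethyl squarate (3,4-dimethoxycyclobut-3-ene-1,2-dione) | COC1=C(OC)C(=O)C1=O | starting material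
7 | hydroxycyclobutenone: 4-hydroxy-2,3-dimethoxycyclobut-2-en-1-one (racemic) | COC1=C(OC)C(=O)C1O | intermediate
8 | methyl semisquarate (3-methoxycyclobut-3-ene-1,2-dione) | COC1=CC(=O)C1=O | intermediate
9 | pyranonylmagnesium chloride: [6-(2,6-dimethoxyphenyl)-4-oxo-4H-pyran-2-yl]magnesium chloride (LiCl complex) | COc1cccc(OC)c1-c1cc(=O)cc([Mg]Cl)o1 | intermediate
10 | 4-[6-(2,6-dimethoxyphenyl)-4-oxo-4H-pyran-2-yl]-4-hydroxy-3-methoxycyclobut-2-en-1-one (racemic) | COC1=CC(=O)C1(O)c1cc(=O)cc(-c2c(OC)cccc2OC)o1 | intermediate
11 | 4-[6-(2,6-dimethoxyphenyl)-4-oxo-4H-pyran-2-yl]-3,4-dimethoxycyclobut-2-en-1-one (racemic) | COC1=CC(=O)C1(OC)c1cc(=O)cc(-c2c(OC)cccc2OC)o1 | intermediate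
12 | dienylketene: (3Z)-4-[6-(2,6-dimethoxyphenyl)-4-oxo-4H-pyran-2-yl]-3,4-dimethoxybuta-1,3-dien-1-one | O=C=C/C(OC)=C(/OC)c1cc(=O)cc(-c2c(OC)cccc2OC)o1 | intermediate
13 | cyclohexadienone: 2-(2,6-dimethoxyphenyl)-7,8-dimethoxy-4aH-chromene-4,5-dione (racemic, transient) | COC1=CC(=O)C2C(=O)C=C(c3c(OC)cccc3OC)OC2=C1OC | intermediate
14 | altisin (5-hydroxy-7,8-dimethoxy-2-(2,6-dimethoxyphenyl)-4H-chromen-4-one) | COc1cccc(OC)c1-c1cc(=O)c2c(O)cc(OC)c(OC)c2o1 | target

Total step count: 5. Longest linear sequence: 4 (steps 1, 3, 4, 5 from 1 and 2; equally steps 2, 3, 4, 5 from 6).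

Three steps most likely to fail

Step 5. The ketene may be consumed by dimerisation or by capture of trace moisture faster than it cyclises onto a double bond that belongs to a vinylogous ester, or prolonged heating may degrade the material. The fallback is a classical chromone construction without any pericyclic step; it sets out from 2 and comes back to the route at 14.
- The commercially available 2'-hydroxy-3',4',6'-trimethoxyacetophenone F1 is doubly deprotonated (LiN(SiMe3)2, THF, −78 to −10 °C) and C-acylated with 2. This is the direct variant of the Baker–Venkataraman sequence and gives 1-(2,6-dimethoxyphenyl)-3-(2-hydroxy-3,4,6-trimethoxyphenyl)propane-1,3-dione F2.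
- Cyclodehydration (H2SO4 cat., AcOH, 95 °C) can involve only the single free phenol and should give 5,7,8-trimethoxy-2-(2,6-dimethoxyphenyl)-4H-chromen-4-one F3.
- BCl3 (CH2Cl2, −78 to 0 °C) should then cleave only the C5 methyl ether, which lies peri to the C4 carbonyl group and chelates boron. These cold anhydrous conditions do not open ring C, and the product is 14.

Step 3. Deprotonation may take place next to the carbonyl group (C3 or C5), where a magnesium species fragments by β-elimination of the ring oxygen. The metalated pyranone may also add in conjugate fashion to pyranone that is not yet metalated. The fallback replaces deprotonation by a magnesium base with halogen–metal exchange; it sets out from 5 and comes back at 9.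
- Zincation with TMPZnCl·LiCl in the presence of MgCl2 (THF, −30 to 25 °C) is known to direct chromone-type rings to the carbon beside the ring oxygen. It should give [6-(2,6-dimethoxyphenyl)-4-oxo-4H-pyran-2-yl]zinc chloride F4, whose covalent carbon–zinc bond neither fragments nor self-adds.
- Quenching with I2 gives 2-(2,6-dimethoxyphenyl)-6-iodo-4H-pyran-4-one F5, which can be purified.
- Iodine–magnesium exchange with iPrMgCl·LiCl (THF, −78 °C) should then generate 9 quickly, with neither amine nor unmetalated pyranone present, and addition of 8 continues as in the route.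

Step 4. Alkylation of the hindered, electron-poor tertiary carbinol may be slow, and the strained ketol may meanwhile suffer ring cleavage or retro-addition on the basic Ag2O surface. The fallback moves the methylation behind the ring expansion; it sets out from 10 and comes back at 14.
- Heating 10 in degassed p-xylene under Ar should trigger the same cascade, since a free C4 hydroxyl group also rotates outward, as in the parent hydroquinone-forming version of the reaction. The expected product is 5,8-dihydroxy-7-methoxy-2-(2,6-dimethoxyphenyl)-4H-chromen-4-one F6, which is kept under Ar to prevent oxidation to the quinone.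
- MeI (1 equiv) and K2CO3 in acetone at rt should then methylate only the C8 hydroxyl group, because the C5 hydroxyl group is tied up in the hydrogen bond to the C4 carbonyl group. This gives 14.

Further compounds
F1 | step 5 | 2'-hydroxy-3',4',6'-trimethoxyacetophenone (purchased) | CC(=O)c1c(O)c(OC)c(OC)cc1OC
F2 | step 5 | 1-(2,6-dimethoxyphenyl)-3-(2-hydroxy-3,4,6-trimethoxyphenyl)propane-1,3-dione | COc1cccc(OC)c1C(=O)CC(=O)c1c(O)c(OC)c(OC)cc1OC
F3 | step 5 | 5,7,8-trimethoxy-2-(2,6-dimethoxyphenyl)-4H-chromen-4-one | COc1cccc(OC)c1-c1cc(=O)c2c(OC)cc(OC)c(OC)c2o1
F4 | step 3 | [6-(2,6-dimethoxyphenyl)-4-oxo-4H-pyran-2-yl]zinc chloride | COc1cccc(OC)c1-c1cc(=O)cc([Zn]Cl)o1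
F5 | step 3 | 2-(2,6-dimethoxyphenyl)-6-iodo-4H-pyran-4-one | COc1cccc(OC)c1-c1cc(=O)cc(I)o1
F6 | step 4 | 5,8-dihydroxy-7-methoxy-2-(2,6-dimethoxyphenyl)-4H-chromen-4-one | COc1cccc(OC)c1-c1cc(=O)c2c(O)cc(OC)c(O)c2o1
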